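Ring B is opened at C6–C7 and C8–C9: a ring A cyclohexane bearing an iodomethyl arm (C6) on quaternary C5 and, trans to it on C10, an (E)-aryl-propenyl arm (C9=C11–aryl) is annulated with methyl acrylate (C7, C8, future C8 methyl). In one radical chain the C6 radical adds to acrylate, the C8 radical closes 6-exo on C9, and the benzylic C11 radical is reduced. The step thus exploits the styrene made of C9, C11 and the arene, turning it into the C9 quaternary centre with its CH2–aryl group. A catalytic conjugate addition sets C10; C5, C9 and C8 are relayed. The C4 methylene is masked as a β-hydroxysilane.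

Key step: step 10

Conventions: avarane numbering is used. C4 bears the exocyclic CH2, C5/C10 are the ring-fusion carbons, C6/C7 the ring B methylenes, C8 the CH(CH3), C9 the quaternary carbon, C11 the benzylic CH2. The arene is numbered C1′ (on C11), C2′ (sulfate oxygen), C3′ (OH), C5′ (CH2OH). β is the face of the C5 methyl. Ar = 2-(benzyloxy)-5-{[tert-butyl(diphenyl)silyl]oxymethyl}-3-{[2-(trimethylsilyl)ethoxy]methoxy}phenyl.

Assumption: the target is taken as the free aryl hydrogen sulfate; sulfated intermediates are handled as salts and are written as the acids.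

Step 1
Reactants: 1 3-bromo-4,5-dihydroxybenzaldehyde
Product: 2 4-(benzyloxy)-3-bromo-5-hydroxybenzaldehyde
Conditions: BnBr (1.05 equiv), Li2CO3, DMF, 40 °C
Reagents that add atoms: benzyl bromide BrCc1ccccc1
Why: Williamson ether synthesis in which the 4-OH, para to the formyl group and flanked by bromine, is the more acidic phenol and is ionised selectively by the weak base, so the oxygen that will later carry the sulfate is the one benzylated.

Step 2
Reactants: 2 4-(benzyloxy)-3-bromo-5-hydroxybenzaldehyde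
Product: 3 4-(benzyloxy)-3-bromo-5-{[2-(trimethylsilyl)ethoxy]methoxy}benzaldehyde
Conditions: SEMCl, i-Pr2NEt, CH2Cl2, 0 °C to rt
Reagents that add atoms: 2-(trimethylsilyl)ethoxymethyl chloride ClCOCC[Si](C)(C)C
Why: Alkoxymethyl ether formation on the remaining phenol gives a base-stable, fluoride-labile ether that cannot migrate to the neighbouring oxygen later.

Step 3
Reactants: 3 4-(benzyloxy)-3-bromo-5-{[2-(trimethylsilyl)ethoxy]methoxy}benzaldehyde
Product: 4 [4-(benzyloxy)-3-bromo-5-{[2-(trimethylsilyl)ethoxy]methoxy}phenyl]methanol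
Conditions: NaBH4, MeOH, 0 °C
Reagents that add atoms: none
Why: Borohydride reduction of the aldehyde to the benzylic alcohol leaves the aryl bromide and both ethers untouched.

Step 4
Reactants: 4 [4-(benzyloxy)-3-bromo-5-{[2-(trimethylsilyl)ethoxy]methoxy}phenyl]methanol
Product: 5 aryl bromide Ar–Br, {[4-(benzyloxy)-3-bromo-5-{[2-(trimethylsilyl)ethoxy]methoxy}phenyl]methoxy}(tert-butyl)diphenylsilane
Conditions: TBDPSCl, imidazole, DMF, rt
Reagents that add atoms: tert-butyl(chloro)diphenylsilane CC(C)(C)[Si](Cl)(c1ccccc1)c1ccccc1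
Why: Silyl ether formation on the primary alcohol gives a group that should survive the organometallic, hydride and radical steps and leave with fluoride at the end.

Step 5
Reactants: 5 aryl bromide Ar–Br
Product: 6 1-Ar-prop-1-yne
Conditions: propyne, PdCl2(MeCN)2 (3 mol %), XPhos (9 mol %), Cs2CO3, MeCN, 70 °C, sealed tube
Reagents that add atoms: propyne CC#C
Why: Copper-free Sonogashira coupling, in which the bulky biaryl phosphine allows oxidative addition into the electron-rich, ortho-alkoxy aryl bromide.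

Step 6
Reactants: 6 1-Ar-prop-1-yne
Product: 8 (E)-2-iodo-1-Ar-prop-1-ene (iodine trans to Ar), via alkenylzirconocene chloride 7 (not isolated)
Conditions: Cp2Zr(H)Cl (1.5 equiv), THF, rt; then I2, 0 °C
Reagents that add atoms: iodine II
Why: Hydrozirconation then iodinolysis, in which syn addition of Zr–H places zirconium on the less hindered methyl-bearing alkyne carbon (excess reagent equilibrates the regioisomers) and iodine replaces zirconium with retention.

Step 7
Reactants: 8 (E)-2-iodo-1-Ar-prop-1-ene, 9 2-methylcyclohex-2-en-1-one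
Product: 13 (2R,3S)-2-(hydroxymethyl)-2-methyl-3-[(E)-1-Ar-prop-1-en-2-yl]cyclohexan-1-one (CH2OH trans to the alkenyl arm), via alkenyllithium 10 (not isolated), via alkenylmagnesium bromide 11 (not isolated), via magnesium enolate 12 (not isolated)
Conditions: 8, t-BuLi (2.0 equiv), Et2O, −78 °C; MgBr2·OEt2; added to 9, Cu(OTf)2 (4 mol %), chiral hydroxyalkyl imidazolinium chloride (NHC precursor, 5 mol %), Et2O, −30 °C; then CH2O (gas), −78 to −20 °C; aq. NH4Cl
Reagents that add atoms: formaldehyde C=O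
Why: Copper-catalysed asymmetric conjugate addition of a Grignard reagent to an α-substituted cyclic enone with aldol trapping, in which the chiral NHC–copper complex (ligand enantiomer chosen for 3S) sets C10 and formaldehyde enters the magnesium enolate anti to the new arm, relaying C5 and placing C6 trans to C9.

Step 8
Reactants: 13 (2R,3S)-2-(hydroxymethyl)-2-methyl-3-[(E)-1-Ar-prop-1-en-2-yl]cyclohexan-1-one
Product: 14 (2S,3S)-2-(iodomethyl)-2-methyl-3-[(E)-1-Ar-prop-1-en-2-yl]cyclohexan-1-one
Conditions: PPh3, I2, imidazole (premixed), PhMe, 80 °C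
Reagents that add atoms: iodine II
Why: Appel iodination of the neopentyl-type primary alcohol (SN2 on the alkoxyphosphonium ion, hence the heating), with elimination excluded by the quaternary α-carbon.

Step 9
Reactants: 14 (2S,3S)-2-(iodomethyl)-2-methyl-3-[(E)-1-Ar-prop-1-en-2-yl]cyclohexan-1-one
Product: 15 (2S,3S)-2-(iodomethyl)-2-methyl-3-[(E)-1-Ar-prop-1-en-2-yl]-1-[(trimethylsilyl)methyl]cyclohexan-1-ol (C1 epimers, carried together)
Conditions: Me3SiCH2Li, CeCl3, THF, −78 °C
Reagents that add atoms: (trimethylsilyl)methyllithium [Li]C[Si](C)(C)C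
Why: Organocerium addition (first stage of a Peterson olefination) to the hindered, enolisable ketone without touching the alkyl iodide; both C4 epimers later give the same exocyclic methylene, and the sp3 C4 protects the coming C6 radical from 1,2-acyl or vinyl shifts.

Step 10
Reactants: 15 (2S,3S)-2-(iodomethyl)-2-methyl-3-[(E)-1-Ar-prop-1-en-2-yl]-1-[(trimethylsilyl)methyl]cyclohexan-1-ol, 16 methyl acrylate
Product: 18 methyl (5S,10S)-9α-(Ar-methyl)-4-hydroxy-5β,9β-dimethyl-4-[(trimethylsilyl)methyl]-trans-decalin-8β-carboxylate (ester equatorial), via C8-epimeric ester mixture 17 (not isolated)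
Conditions: (Me3Si)3SiH (1.3 equiv) and AIBN (0.2 equiv) by syringe pump, 16 (8 equiv), PhH (0.02 M), 80 °C; evaporate; NaOMe (0.3 equiv), MeOH, 40 °C
Reagents that add atoms: none
Why: Iodine abstraction by the silyl radical gives the neopentyl C6 radical, which cannot close on its own styrene (4-exo or 5-endo) and adds to methyl acrylate (C6–C7); the electrophilic α-ester C8 radical then attacks the electron-rich styrene at C9 (C8–C9) and the benzylic C11 radical takes hydrogen from the silane, so one chain makes both bonds and the CH2–aryl group. The closest known reaction type is the reductive radical annulation of an alkyl halide with an acrylate (Giese addition, exo cyclisation, hydrogen transfer). Ring B closes 6-exo-trig, attack at C11 (7-endo) being disfavoured by ring size and by loss of the benzylic radical, and the trans ring fusion is already fixed by the trans C6 and C9 arms on ring A. C9 is controlled by the chair transition state in which C10–H lies near the plane of C9=C11 (allylic strain), which puts C11 equatorial and the C9 methyl axial and syn to the C5 methyl, and the same epimer is the more stable one if the closure is reversible; both alkene geometries lead to it. C8 is not fixed by the radical step but by the NaOMe equilibration towards the equatorial 8β ester. The step needs the C6 radical to choose acrylate over 1,5-hydrogen transfer or skeletal shifts and the C8 radical to cyclise before it is reduced or adds a second acrylate, which excess acrylate, the sp3 C4 and a low stationary silane concentration should secure.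

Step 11
Reactants: 18 methyl 8β-carboxylate
Product: 19 (5S,10S)-9α-(Ar-methyl)-8β-(hydroxymethyl)-5β,9β-dimethyl-4-[(trimethylsilyl)methyl]-trans-decalin-4-ol
Conditions: LiAlH4, THF, 0 °C
Reagents that add atoms: none
Why: Hydride reduction of the ester to the primary alcohol, with the tertiary alcohol, the ethers and the silyl ether unaffected at 0 °C.

Step 12
Reactants: 19 8β-(hydroxymethyl) diol
Product: 20 primary tosylate of 19, (5S,10S)-9α-(Ar-methyl)-5β,9β-dimethyl-8β-[(tosyloxy)methyl]-4-[(trimethylsilyl)methyl]-trans-decalin-4-ol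
Conditions: TsCl, pyridine, DMAP (cat.), CH2Cl2, 0 °C to rt
Reagents that add atoms: p-toluenesulfonyl chloride Cc1ccc(cc1)S(=O)(=O)Cl
Why: Selective sulfonylation of the primary alcohol; the hindered tertiary alcohol does not react, so the β-hydroxysilane stays intact.

Step 13
Reactants: 20 primary tosylate
Product: 21 (5S,10S)-9α-(Ar-methyl)-5β,8β,9β-trimethyl-4-[(trimethylsilyl)methyl]-trans-decalin-4-ol
Conditions: LiEt3BH, THF, 0 °C to rt
Reagents that add atoms: none
Why: SN2 displacement of the tosylate by hydride turns the former ester carbon into the equatorial C8 methyl without touching the C8 stereocentre.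

Step 14
Reactants: 21 8β-methyl compound
Product: 22 phenol, compound 21 with the 2′-benzyl ether replaced by OH
Conditions: H2 (1 atm), Pd/C, EtOAc, rt
Reagents that add atoms: none
Why: Hydrogenolysis of the aryl benzyl ether, placed here because no C=C bond is present while C4 is still masked; the SEM ether and the benzylic silyl ether should be retained under neutral conditions.

Step 15
Reactants: 22 phenol
Product: 24 2-{[(1R,2S,4aS,8aS)-1,2,4a-trimethyl-5-methylidenedecahydronaphthalen-1-yl]methyl}-4-{[tert-butyl(diphenyl)silyl]oxymethyl}-6-{[2-(trimethylsilyl)ethoxy]methoxy}phenyl hydrogen sulfate, via potassium phenoxide 23 (not isolated)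
Conditions: KH (2.1 equiv), THF, 0 °C to rt, argon; then SO3·NMe3 (3 equiv), DMF, rt to 40 °C; aqueous work-up
Reagents that add atoms: sulfur trioxide–trimethylamine complex C[N+](C)(C)S(=O)(=O)[O-]
Why: Base-induced Peterson elimination of the potassium β-silyl alkoxide gives only the exocyclic C4=CH2, and the potassium phenoxide is then sulfated by the SO3–amine complex; the neighbouring oxygens are blocked as non-migrating ethers, so only O–C2′ is sulfated.

Step 16
Reactants: 24 protected aryl hydrogen sulfate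
Product: 25 2-{[(1R,2S,4aS,8aS)-1,2,4a-trimethyl-5-methylidenedecahydronaphthalen-1-yl]methyl}-6-hydroxy-4-(hydroxymethyl)phenyl hydrogen sulfate (target)
Conditions: n-Bu4NF (6 equiv), THF/DMPU, 60 °C; then Dowex 50W (H+ form), MeOH/H2O, 0 °C, brief
Reagents that add atoms: none
Why: Fluoride cleavage of the silyl ether and of the SEM ether (fragmentation to ethene, formaldehyde and fluorosilane) under conditions that aryl sulfate monoesters and the exocyclic alkene should tolerate, followed by cation exchange to the hydrogen sulfate.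

Compound list
1 | 3-bromo-4,5-dihydroxybenzaldehyde | Brc1cc(C=O)cc(O)c1O | starting material
2 | 4-(benzyloxy)-3-bromo-5-hydroxybenzaldehyde | Brc1cc(C=O)cc(O)c1OCc2ccccc2 | intermediate
3 | 4-(benzyloxy)-3-bromo-5-{[2-(trimethylsilyl)ethoxy]methoxy}benzaldehyde | Brc1cc(C=O)cc(OCOCC[Si](C)(C)C)c1OCc2ccccc2 | intermediate
4 | [4-(benzyloxy)-3-bromo-5-{[2-(trimethylsilyl)ethoxy]methoxy}phenyl]methanol | Brc1cc(CO)cc(OCOCC[Si](C)(C)C)c1OCc2ccccc2 | intermediate
5 | aryl bromide Ar–Br (TBDPS ether of 4) | Brc1cc(CO[Si](c2ccccc2)(c3ccccc3)C(C)(C)C)cc(OCOCC[Si](C)(C)C)c1OCc4ccccc4 | intermediate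
6 | 1-Ar-prop-1-yne | CC#Cc1cc(CO[Si](c2ccccc2)(c3ccccc3)C(C)(C)C)cc(OCOCC[Si](C)(C)C)c1OCc4ccccc4 | intermediate
7 | chloro[(E)-1-Ar-prop-1-en-2-yl]bis(cyclopentadienyl)zirconium (Zr trans to Ar) | Cl[Zr](C1C=CC=C1)(C2C=CC=C2)/C(C)=C/c3cc(CO[Si](c4ccccc4)(c5ccccc5)C(C)(C)C)cc(OCOCC[Si](C)(C)C)c3OCc6ccccc6 | intermediate (not isolated)
8 | (E)-2-iodo-1-Ar-prop-1-ene | I/C(C)=C/c1cc(CO[Si](c2ccccc2)(c3ccccc3)C(C)(C)C)cc(OCOCC[Si](C)(C)C)c1OCc4ccccc4 | intermediate
9 | 2-methylcyclohex-2-en-1-one | CC1=CCCCC1=O | starting material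
10 | (Z)-1-Ar-prop-1-en-2-yllithium | [Li]/C(C)=C/c1cc(CO[Si](c2ccccc2)(c3ccccc3)C(C)(C)C)cc(OCOCC[Si](C)(C)C)c1OCc4ccccc4 | intermediate (not isolated)
11 | (E)-1-Ar-prop-1-en-2-ylmagnesium bromide | Br[Mg]/C(C)=C/c1cc(CO[Si](c2ccccc2)(c3ccccc3)C(C)(C)C)cc(OCOCC[Si](C)(C)C)c1OCc4ccccc4 | intermediate (not isolated)
12 | bromomagnesium enolate of (3S)-2-methyl-3-[(E)-1-Ar-prop-1-en-2-yl]cyclohexan-1-one | CC1=C(O[Mg]Br)CCC[C@H]1/C(C)=C/c2cc(CO[Si](c3ccccc3)(c4ccccc4)C(C)(C)C)cc(OCOCC[Si](C)(C)C)c2OCc5ccccc5 | intermediate (not isolated)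
13 | (2R,3S)-2-(hydroxymethyl)-2-methyl-3-[(E)-1-Ar-prop-1-en-2-yl]cyclohexan-1-one | O=C1CCC[C@@H](/C(C)=C/c2cc(CO[Si](c3ccccc3)(c4ccccc4)C(C)(C)C)cc(OCOCC[Si](C)(C)C)c2OCc5ccccc5)[C@]1(C)CO | intermediate
14 | (2S,3S)-2-(iodomethyl)-2-methyl-3-[(E)-1-Ar-prop-1-en-2-yl]cyclohexan-1-one | O=C1CCC[C@@H](/C(C)=C/c2cc(CO[Si](c3ccccc3)(c4ccccc4)C(C)(C)C)cc(OCOCC[Si](C)(C)C)c2OCc5ccccc5)[C@]1(C)CI | intermediate
15 | (2S,3S)-2-(iodomethyl)-2-methyl-3-[(E)-1-Ar-prop-1-en-2-yl]-1-[(trimethylsilyl)methyl]cyclohexan-1-ol (C1 epimers, C1 left undefined) | C[Si](C)(C)CC1(O)CCC[C@@H](/C(C)=C/c2cc(CO[Si](c3ccccc3)(c4ccccc4)C(C)(C)C)cc(OCOCC[Si](C)(C)C)c2OCc5ccccc5)[C@]1(C)CI | intermediate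
16 | methyl acrylate | C=CC(=O)OC | starting material
17 | C8-epimeric mixture of ester 18 (C8 undefined) | C[Si](C)(C)CC1(O)CCC[C@H]2[C@](C)(Cc3cc(CO[Si](c4ccccc4)(c5ccccc5)C(C)(C)C)cc(OCOCC[Si](C)(C)C)c3OCc6ccccc6)C(C(=O)OC)CC[C@]12C | intermediate (not isolated)
18 | methyl (5S,10S)-9α-(Ar-methyl)-4-hydroxy-5β,9β-dimethyl-4-[(trimethylsilyl)methyl]-trans-decalin-8β-carboxylate | C[Si](C)(C)CC1(O)CCC[C@H]2[C@](C)(Cc3cc(CO[Si](c4ccccc4)(c5ccccc5)C(C)(C)C)cc(OCOCC[Si](C)(C)C)c3OCc6ccccc6)[C@@H](C(=O)OC)CC[C@]12C | intermediate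
19 | (5S,10S)-9α-(Ar-methyl)-8β-(hydroxymethyl)-5β,9β-dimethyl-4-[(trimethylsilyl)methyl]-trans-decalin-4-ol | C[Si](C)(C)CC1(O)CCC[C@H]2[C@](C)(Cc3cc(CO[Si](c4ccccc4)(c5ccccc5)C(C)(C)C)cc(OCOCC[Si](C)(C)C)c3OCc6ccccc6)[C@@H](CO)CC[C@]12C | intermediate
20 | primary tosylate of 19 | C[Si](C)(C)CC1(O)CCC[C@H]2[C@](C)(Cc3cc(CO[Si](c4ccccc4)(c5ccccc5)C(C)(C)C)cc(OCOCC[Si](C)(C)C)c3OCc6ccccc6)[C@@H](COS(=O)(=O)c7ccc(C)cc7)CC[C@]12C | intermediate
21 | (5S,10S)-9α-(Ar-methyl)-5β,8β,9β-trimethyl-4-[(trimethylsilyl)methyl]-trans-decalin-4-ol | C[Si](C)(C)CC1(O)CCC[C@H]2[C@](C)(Cc3cc(CO[Si](c4ccccc4)(c5ccccc5)C(C)(C)C)cc(OCOCC[Si](C)(C)C)c3OCc6ccccc6)[C@@H](C)CC[C@]12C | intermediate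
22 | phenol: 21 with 2′-OH in place of the benzyl ether | C[Si](C)(C)CC1(O)CCC[C@H]2[C@](C)(Cc3cc(CO[Si](c4ccccc4)(c5ccccc5)C(C)(C)C)cc(OCOCC[Si](C)(C)C)c3O)[C@@H](C)CC[C@]12C | intermediate
23 | potassium 2′-phenoxide of the 4-methylidene compound | [K+].C=C1CCC[C@H]2[C@](C)(Cc3cc(CO[Si](c4ccccc4)(c5ccccc5)C(C)(C)C)cc(OCOCC[Si](C)(C)C)c3[O-])[C@@H](C)CC[C@]12C | intermediate (not isolated)
24 | protected aryl hydrogen sulfate (2′-OSO3H, 3′-OSEM, 5′-CH2OTBDPS, 4-methylidene) | C=C1CCC[C@H]2[C@](C)(Cc3cc(CO[Si](c4ccccc4)(c5ccccc5)C(C)(C)C)cc(OCOCC[Si](C)(C)C)c3OS(=O)(=O)O)[C@@H](C)CC[C@]12C | intermediate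
25 | 2-{[(1R,2S,4aS,8aS)-1,2,4a-trimethyl-5-methylidenedecahydronaphthalen-1-yl]methyl}-6-hydroxy-4-(hydroxymethyl)phenyl hydrogen sulfate | C=C1CCC[C@H]2[C@](C)(Cc3cc(CO)cc(O)c3OS(=O)(=O)O)[C@@H](C)CC[C@]12C | target

Total step count: 16. Longest linear sequence: 16 steps (1 to 25); 9 and 16 are commercial and enter at steps 7 and 10.

Steps most likely to fail

Step 10. The C8 radical may be reduced or may add a second acrylate before it closes on the hindered C9, and the face selection at C9 may be incomplete. The fallback separates the two bond formations. It sets out from 15 and 16: a Giese addition with Bu3SnH at ordinary concentration (AIBN, PhH, 80 °C) should stop at the open-chain propanoate ester F1. Enolisation and bromination (LDA, 2.2 equiv, TMSCl, then NBS) would give the α-bromo ester F2. Slow addition of Bu3SnH/AIBN at high dilution then generates the C8 radical alone, with no acrylate present, and its 6-exo closure on C9 gives the ester mixture 17. After NaOMe equilibration the route is rejoined at 18.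

Step 7. The hindered, α-branched alkenyl Grignard reagent may add 1,2 or with poor facial discrimination, and capture of the magnesium enolate by gaseous formaldehyde may be incomplete. The fallback changes the nucleophile and decouples the C5–C6 bond formation. It sets out from 8 and 9: alkenyllithium 10 is transmetallated with Me2AlCl to the alkenyl(dimethyl)alane F3, which is added to 9 under Cu(OTf)2/chiral phosphoramidite catalysis (Et2O, −30 °C). The aluminium enolate is silylated with TMSOTf to the trimethylsilyl enol ether F4. A Mukaiyama-type hydroxymethylation (aqueous CH2O, Sc(OTf)3, THF, rt) then brings in C6 anti to the C10 arm and returns to 13.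

Step 15. Sulfation of the doubly flanked phenoxide may stall, and the phenoxide para to the silyloxymethyl group may be lost by elimination to a quinone methide or by air oxidation during the one-pot sequence. The fallback installs the sulfate as a neutral diester. It sets out from 22: Peterson elimination with KH followed by aqueous work-up gives the free 4-methylidene phenol F5. Sulfurylation with 2,2,2-trichloroethyl chlorosulfate (Et3N, DMAP, CH2Cl2) gives the aryl 2,2,2-trichloroethyl sulfate F6. Reductive unmasking (Zn dust, HCO2NH4, MeOH, rt) returns to 24.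

Further compounds
F1 | step 10 | open-chain propanoate ester (15 with CH2I replaced by CH2CH2CO2CH3) | C[Si](C)(C)CC1(O)CCC[C@@H](/C(C)=C/c2cc(CO[Si](c3ccccc3)(c4ccccc4)C(C)(C)C)cc(OCOCC[Si](C)(C)C)c2OCc5ccccc5)[C@]1(C)CCC(=O)OC
F2 | step 10 | α-bromo ester of F1 | C[Si](C)(C)CC1(O)CCC[C@@H](/C(C)=C/c2cc(CO[Si](c3ccccc3)(c4ccccc4)C(C)(C)C)cc(OCOCC[Si](C)(C)C)c2OCc5ccccc5)[C@]1(C)CCC(Br)C(=O)OC
F3 | step 7 | dimethyl[(E)-1-Ar-prop-1-en-2-yl]alane | C[Al](C)/C(C)=C/c1cc(CO[Si](c2ccccc2)(c3ccccc3)C(C)(C)C)cc(OCOCC[Si](C)(C)C)c1OCc4ccccc4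
F4 | step 7 | trimethylsilyl enol ether of (3S)-2-methyl-3-[(E)-1-Ar-prop-1-en-2-yl]cyclohexan-1-one | CC1=C(O[Si](C)(C)C)CCC[C@H]1/C(C)=C/c2cc(CO[Si](c3ccccc3)(c4ccccc4)C(C)(C)C)cc(OCOCC[Si](C)(C)C)c2OCc5ccccc5
F5 | step 15 | free 4-methylidene phenol (neutral form of 23) | C=C1CCC[C@H]2[C@](C)(Cc3cc(CO[Si](c4ccccc4)(c5ccccc5)C(C)(C)C)cc(OCOCC[Si](C)(C)C)c3O)[C@@H](C)CC[C@]12C
F6 | step 15 | aryl 2,2,2-trichloroethyl sulfate of F5 | C=C1CCC[C@H]2[C@](C)(Cc3cc(CO[Si](c4ccccc4)(c5ccccc5)C(C)(C)C)cc(OCOCC[Si](C)(C)C)c3OS(=O)(=O)OCC(Cl)(Cl)Cl)[C@@H](C)CC[C@]12C
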